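All runs were generated by integration with constants of no real substance, and the scatter is random.

A closed flask (blue), a flask dosed with substrate (teal), a plug-flow tube (ochre) and a stirred tank (violet) take the same charge of substrate and free catalyst, and you want the one that ends with the most target.

| flask | substrate | free catalyst | remark | time |
|---|---|---|---|---|
| dusk | 0.21 M | 0.42 mM | run made earlier |  |
| summer | 0.14 M | 0.42 mM | run made earlier |  |
| autumn | 0.32 M | 0.42 mM | run made earlier |  |
| noon | 0.21 M | 0.21 mM | run made earlier |  |
| blue | 0.21 M | 0.42 mM | everything together in a closed stirred flask, run for 2.5 min | 2.5 min |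
| teal | 0.21 M (fed, over 1.25 min) | 0.42 mM | all but substrate at the start; substrate goes in evenly over 1.25 min, the run ends at 2.5 min | 2.5 min |
| ochre | 0.21 M | 0.42 mM | a tube with plug flow, the mixed feed as stated, residence time 2.5 min | 2.5 min |
| violet | 0.21 M | 0.42 mM | one stirred flow tank at steady state, fed with the mixture as stated, mean residence time 2.5 min |  |

dusk run (percent of the substrate charged)

| time / min | target / % | substrate / % |
|---|---|---|
| 0.333 | 26.3 | 0 |
| 0.833 | 26.2 | 0 |
| 1.50 | 26.2 | 0 |
| 2.50 | 26.2 | 0 |

summer run (percent of the substrate charged)

| time / s | target / % | substrate / % |
|---|---|---|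
| 10.0 | 32.6 | 3.2 |
| 15.0 | 34.4 | 0.4 |
| 40.0 | 35.0 | 0.7 |
| 90.0 | 35.6 | 0 |

autumn run (percent of the substrate charged)

| time / s | target / % | substrate / % |
|---|---|---|
| 10.0 | 16.4 | 2.1 |
| 15.0 | 17.3 | 0 |
| 40.0 | 18.1 | 0 |
| 90.0 | 18.3 | 0.4 |

noon run (percent of the substrate charged)

| time / s | target / % | substrate / % |
|---|---|---|
| 25.0 | 16.6 | 1.0 |
| 50.0 | 18.2 | 0.5 |
| 60.0 | 17.5 | 0.3 |
| 90.0 | 17.7 | 0 |

(each reading ± 0.5 percentage points)

- the stated concentrations are those of everything mixed, before any reaction; amounts are the same in each set-up
- the analysis behind the earlier runs scatters by 0.5 percentage points, standard deviation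
- the feed brings no volume worth counting
- the earlier runs were made in a closed, stirred flask

1. the set-up with the highest amount of target at the outlet or at the end, in percent of the substrate put in ("none" if the first two lie within 2 percentage points) (blue / teal / ochre / violet / none)
2. amount of target at the outlet or at the end, in percent of the substrate put in, blue
3. amount of target at the outlet or at the end, in percent of the substrate put in, teal
4. amount of target at the outlet or at the end, in percent of the substrate put in, ochre
5. amount of target at the outlet or at the end, in percent of the substrate put in, violet

The closed runs look contradictory. In autumn substrate reads 0% by 15.0 s, so it has reacted, yet raising the charge from 0.14 M in summer to 0.32 M in autumn moved the target from 0.0498 M to 0.0586 M. Of the 0.110 M that autumn holds beyond dusk, 3.22% became target, far less than the 35.6% of summer's charge. So a side path takes substrate while its level is high. At low level the opposite holds: summer's 3.2% at 10.0 s was followed by 3 percentage points more target.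

The share therefore follows the level, not the charge, and slow entry keeps the level nearly constant. Freeze it: inflow equals k times level, with k the pseudo-first-order constant of that low-level tail. In summer, substrate between 10.0 s and 15.0 s reads 0.416 s⁻¹, and the target's rise reads 0.183 s⁻¹. The scatter can't part these, so I take their geometric mean, 0.276 s⁻¹.

For violet the held level, charge divided by k and residence time, 0.00507 M, leaves 2.41% unreacted, so I reckon its yield below 97.6%. Teal, fed over 1.25 min, holds 0.0101 M, twice violet's level, so I expect it to lose more to the side path. Blue and ochre start at the full charge, as dusk did, so I expect 26.2%. I put violet first.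

The forecast gives 26.2% for blue, 88% for teal, 26.2% for ochre and 93% for violet, and ends: “Violet is best.”

The flasks give 26.2% for blue, 83.2% for teal, 26.2% for ochre and 88.9% for violet, so violet leads.

    2 substrate → self-condensation product (k = 2.40 M⁻¹ s⁻¹)
    catalyst intermediate A ⇌ catalyst intermediate B (K = 0.810, k = 110 s⁻¹)
    catalyst intermediate B → free catalyst + target (k = 120 s⁻¹)
    substrate + free catalyst → catalyst intermediate A (k = 640 M⁻¹ s⁻¹)

Violet's tank stands at 0.00504 M of substrate, with 2.40% of the charge unreacted, against the held level of 0.00507 M. The back-mixing in that tank is the main reason for violet's yield: with it taken away, violet gives 26.2% instead of 88.9%, a change of 63 points. Teal, dosed twice as fast, reached 0.0101 M of substrate at its highest, against a held level of 0.0101 M.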